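The closed, stirred vessel holds two phases: the reagent is charged in the second, and the target rises and fades in the first.

| flask | starting material | reagent in the second phase | remark | time | volume of the second phase over the first |
|---|---|---|---|---|---|
| south-east | 20 mM | 15 mM | run made earlier |  |  |
| east | 20 mM | 33 mM | run made earlier |  |  |
| north-west | 40 mM | 22 mM | run made earlier |  |  |
| flask | 20 mM | 22.0 mM |  | 6.0 d | 0.50 |

| run | time / d | target / % |
|---|---|---|
| south-east | 0.625 | 3 |
| south-east | 0.833 | 6 |
| south-east | 1.25 | 9 |
| south-east | 2.08 | 8 |
| south-east | 3.00 | 5 |
| south-east | 5.00 | 9 |
| south-east | 8.00 | 3 |
| east | 1.04 | 15 |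
| east | 2.08 | 17 |
| east | 3.00 | 11 |
| east | 4.00 | 9 |
| east | 5.00 | 8 |
| east | 6.00 | 4 |
| east | 8.00 | 6 |
| north-west | 1.25 | 4 |
| north-west | 3.00 | 4 |
| north-west | 4.00 | 4 |
| north-west | 6.00 | 1 |
| north-west | 8.00 | 0 |

(standard deviation of a reading: 1.5 percentage points)

- in the second phase: reagent in the second phase; everything else is in the first
- charges count per volume of the first phase; a concentration in a rate is the amount of a species over the volume of its own phase; every rate counts per litre of the first phase
- the earlier runs hold the two phases in the same ratio of volumes as the flask asked about

* the target standing at 6.0 d, as a percentage of the starting material charged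
* the change that raises the amount of target at 6.0 d, in percent of the starting material charged most ("none" if none brings more than 2 percentage points) (oak / cedar / none)
* amount of target at 6.0 d, in percent of the starting material charged, after cedar

- oak: doubling the amount of reagent in the second phase, all else as stated
- cedar: doubling the transfer coefficient of the reagent in the second phase, all else as stated

In the east run the target climbs to 17% at 2.08 d and falls afterwards, so we place the crossing, where loss overtakes making, near that time. The south-east and east runs share [starting material] and were both read at 2.08 d and 8.00 d. Summing the two runs at each time damps the scatter, and the ratio of the sums gives 0.173 d⁻¹. This is a first fade rate, the first-order rate at which the target falls past the crossing.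

Our flask has [reagent in the second phase] of 22.0 mM, which lies 0.389 of the way from the south-east run to the east run. Interpolating the readings at 2.08 d gives a height of 11.5%, and the fade rate carries that to 5.85% at 6.0 d.

The weak link is the fade rate: its late sum of 9.00% is smaller than its early sum of 25.0%, and each reading is good to 1.5 percentage points, so the late end carries the larger relative error. So we widen both ends, summing the two runs at 2.08 d and 3.00 d for the early end and at 5.00 d and 8.00 d for the late end. That gives 0.115 d⁻¹, the fade rate we carry. The same early readings, interpolated as before, put the flask at 9.42% at 2.54 d, and we commit to 6.33%.

The forecast gives 5.5%, below ours, with 5% after cedar and oak as the best change, holding that “Doubling the reagent should raise the peak and tail substantially”.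

The flask stands at 4.53%. Oak moves it by −1.5 points and cedar by −0.41 points, so the best change is none, and after cedar it holds 4.12%.

    reagent in the reaction phase ⇌ reagent in the second phase, rate k1*([reagent in the reaction phase] - [reagent in the second phase]/K1) per volume of the first phase (partition coefficient = 1.80, kL = 0.0326 h⁻¹)
    reagent in the reaction phase + target → over-reacted product (k = 0.755 M⁻¹ h⁻¹)
    starting material + reagent in the reaction phase → target (k = 1.80 M⁻¹ h⁻¹)
    target → over-reaction product (k = 0.0201 h⁻¹)
    starting material + target → side product (k = 3.39 M⁻¹ h⁻¹)

From 8.74% at 3.00 d to 4.53%, this flask fades at 0.219 d⁻¹, faster than our fade rate. Read at 2.5 d instead, the same height and fade rate give 9.46%, and that neighbouring flask holds 9.55%.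

The earlier runs and the new flask come from a simulation for substances that don't exist.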